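The runs stem from a simulated flask with constants of no real substance; the scatter is artificial.

If Ek is the limiting reagent and one Ek goes into each Rx, the bench rule stops Rx when Ek is used up, which here allows 90.0% of the Ze charged, since 0.297 M of Ek is less than the 0.33 M of Ze.

| setting | Thursday's | Tuesday's | cedar | larch | ash |
|---|---|---|---|---|---|
| Ze | 0.46 M (fed, over 3.0 min) | 0.73 M (fed, over 3.0 min) | 0.33 M (fed, over 3.0 min) | 0.33 M (fed, over 3.0 min) | 0.33 M (fed, over 3.0 min) |
| Ek | 0.297 M | 0.297 M | 0.297 M | 0.297 M | 0.297 M |
| Ky | 1.65 M | 1.65 M | 1.65 M | 1.65 M | 1.65 M |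
| Ez | 3.3 mM | 3.3 mM | 3.3 mM | 3.3 mM | 3.3 mM |
| temperature | 22 °C | 50 °C | 10 °C | 35 °C | 60 °C |
| remark | run made earlier | run made earlier |  |  |  |
| time |  |  | 20 min | 20 min | 20 min |

| run | time / min | Rx / % |
|---|---|---|
| Thursday's | 1.00 | 1 |
| Thursday's | 1.50 | 5 |
| Thursday's | 2.00 | 7 |
| Thursday's | 3.00 | 12 |
| Thursday's | 6.00 | 25 |
| Thursday's | 8.00 | 31 |
| Thursday's | 15.0 | 36 |
| Tuesday's | 0.250 | 0 |
| Tuesday's | 0.417 | 2 |
| Tuesday's | 0.500 | 3 |
| Tuesday's | 0.833 | 5 |
| Tuesday's | 1.33 | 9 |
| Tuesday's | 2.00 | 15 |
| Tuesday's | 3.00 | 23 |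

(scatter of a reading: 1.5 percentage points)

- which flask leads in amount of Rx, in percent of the Ze charged ("all alike" within 1.5 percentage points) (cedar / larch / ash / all alike)
- how much Rx is there at the end, in percent of the Ze charged: cedar
- how much Rx is there at the end, in percent of the Ze charged: larch
- how much Rx is there at the end, in percent of the Ze charged: ash

- what was read earlier has a scatter of 1.5 percentage points, one standard deviation
- percentages count the whole charge, also what has not yet gone in

Thursday's run shows where that rule stops working. Its ratio of charges allows 64.6%, but it reads 36% at 15.0 min. It gains 13 percentage points between 3.00 min and 6.00 min, and 5 points between 8.00 min and 15.0 min, so it is nearly standing. Its 0.166 M of Rx is 55.8% of the Ek charged, and subtracting one Ze and one Ek for each Rx leaves 0.294 M of Ze and 0.131 M of Ek by my count. A flask that slows with both partners present looks to me like an equilibrium, so I freeze the quotient, which reads 4.28 M⁻¹: the standstill quotient, [Rx]/([Ze][Ek]) where the flask stops. It is a reading, with the scatter of its percentages. Tuesday's run, still climbing at 3.00 min, gives 2.31 M⁻¹, which is lower than the standstill quotient, as a flask short of its stop should.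

Cedar, larch and ash have equal charges, so if the standstill quotient does not move with temperature, setting [Rx]/([Ze][Ek]) equal to it gives them the same stop: 0.135 M of Rx, or 40.9% of the Ze charged. I expect larch and ash level there and cedar, the coldest of the flasks, at or under it.

The forecast names ash as leader, with cedar 50% (36% to 68%), larch 62% (45% to 82%) and ash 66% (40% to 88%), and says “Warmer flasks should go further”.

The flasks give cedar 36.2%, larch 44.2% and ash 37.8%, so larch leads: cedar ends 4.7 points under my stop, larch 3.3 points over it and ash 3.1 points under it.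

    Ky + Ek + Ez → Ez + Dw (k = 0.0501 M⁻² s⁻¹, Ea = 41.0 kJ mol⁻¹)
    Ze + Ek + Ez ⇌ Ez + Rx (K = 7.33 M⁻¹, k = 3.86 M⁻² s⁻¹, Ea = 45.0 kJ mol⁻¹, ΔH = 7.00 kJ mol⁻¹)
    (constants at 35 °C)

A neighbour of ash takes 0.74 M of Ek, with the other charges, the temperature and the time unchanged. With the same standstill quotient and the same equation, I get 0.227 M of Rx, or 68.8% of the Ze charged. The neighbour gives 65.4%, which is 3.3 points under that reckoning and above the 37.8% of ash. Its Ek stands at 2.24 equiv to Ze, and 34.6% of the Ze charged remains as Ze at the end.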